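**Retrosynthetic overview**

1. Target ⇒ C6–C4 bond (made last): fisetinidol-(4β→8)-catechin plus the flavan-4-yl cation released from (+)-mollisacacidin.
2. Dimer ⇒ C8–C4 bond: (+)-catechin (bought, all three rings intact) plus the same flavan-3,4-diol.
3. (+)-Mollisacacidin ⇒ tri-O-benzyl-(+)-fustin (debenzylation and C4 reduction in one flask); fustin core ⇒ key disconnections O1–C2 and C3–O, so both C–O bonds, ring C and the C2/C3 stereocentres come from one asymmetric oxidative cyclisation of a 2'-hydroxychalcone.
4. Chalcone ⇒ Claisen–Schmidt union of two benzyl-protected aromatic building blocks.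
5. Ring order: the pyranone ring C of the fisetinidol unit is the only ring built (by C–O closure); the diol is made once and used twice, and the interflavan bonds are set on unprotected phenols, C8 first, C6 second.

Assumption: the target is read as fisetinidol-(4β→8)-catechin-(6→4α)-fisetinidol (C8-linked unit 2R,3S,4R with 3,4-cis; C6-linked unit 2R,3S,4S with 3,4-trans; catechin core 2R,3S), and building blocks 1 and 2 are taken as catalogue chemicals.

**Route**

Step 1
Reactants: 1 1-[4-(benzyloxy)-2-hydroxyphenyl]ethanone; 2 3,4-bis(benzyloxy)benzaldehyde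
Product: 3 (E)-1-[4-(benzyloxy)-2-hydroxyphenyl]-3-[3,4-bis(benzyloxy)phenyl]prop-2-en-1-one
Conditions: KOH (50% aq, 5 equiv), EtOH, rt, 36 h; then aq HCl to pH 4, filter
Reagents that add atoms: none
Why: Claisen–Schmidt aldol condensation of an aryl methyl ketone with a non-enolisable aldehyde, the E-enone forming under thermodynamic control and the 2'-OH being carried as its phenoxide.

Step 2
Reactants: 3 (E)-2'-hydroxychalcone
Product: 5 (2R,3R)-7-(benzyloxy)-2-[3,4-bis(benzyloxy)phenyl]-3-hydroxychroman-4-one, via chalcone epoxide 4 (not isolated)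
Conditions: (S)-bis(3,5-dimethylphenyl)(pyrrolidin-2-yl)methanol (20 mol%), TBHP (1.3 equiv, in decane), toluene–hexane 1:1, 4 °C, 72 h; then Et3N (0.5 equiv), rt, 2 h; recrystallise (EtOAc–hexane)
Reagents that add atoms: tert-butyl hydroperoxide, CC(C)(C)OO
Why: Proposed new method: an organocatalytic enantioselective Algar–Flynn–Oyamada cyclisation stopped at the dihydroflavonol level, in which the amino alcohol and TBHP form an ammonium tert-butylperoxide ion pair held by the catalyst OH against the chalcone carbonyl (the 2'-OH staying locked in its internal O–H···O=C hydrogen bond in the non-polar medium), so that face-selective conjugate addition and O–O closure give the (2R,3S)-epoxide 4 (first C–O bond, sets C3), after which the free 2'-phenol opens the epoxide 6-endo at the electron-rich benzylic carbon with inversion (second C–O bond, closes ring C, sets C2) to give the 2,3-trans (2R,3R) product; the closest known reactions are the diarylprolinol/TBHP Weitz–Scheffer epoxidation of simple chalcones and the non-asymmetric alkaline-peroxide Algar–Flynn–Oyamada reaction, and the hydrogen-peroxide-free, weakly basic medium is chosen so that the product is not oxidised on to the flavonol.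

Step 3
Reactants: 5 tri-O-benzyl-(+)-fustin
Product: 7 (2R,3S,4R)-2-(3,4-dihydroxyphenyl)chromane-3,4,7-triol ((+)-mollisacacidin), via (+)-fustin 6 (not isolated)
Conditions: H2 (1 atm), 10% Pd/C, THF–MeOH 1:1, rt, 4 h; filter through Celite under N2; then NaBH4 (4 equiv), 0 °C to rt, 2 h; AcOH to pH 6, EtOAc extraction
Reagents that add atoms: none
Why: Catalytic hydrogenolysis of the three aryl benzyl ethers at 1 atm leaves the chromanone carbonyl and C2/C3 untouched, and borohydride reduction of the free-phenolic dihydroflavonol in the same solution then delivers hydride axially to the C4 ketone to give the all-equatorial 2,3-trans-3,4-trans diol (new C4 centre set R by substrate control), the near-neutral quench keeping this acid-labile benzylic diol from ionising before it is wanted.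

Step 4
Reactants: 7 (+)-mollisacacidin; 8 (+)-catechin
Product: 9 fisetinidol-(4β→8)-catechin
Conditions: 7 (1 equiv), 8 (4 equiv), 0.1 M aq HCl, rt, 24 h, N2; EtOAc extraction; Sephadex LH-20 (EtOH), then reversed-phase HPLC
Reagents that add atoms: none
Why: In dilute acid the benzylic C4–OH of 7, para to the 7-OH, ionises to a stabilised flavan-4-yl cation that is captured by C8 of catechin, its most reactive phloroglucinol carbon, in a biomimetic SN1 Friedel–Crafts alkylation; the 5-deoxy 2,3-trans cation is attacked on both faces (4α:4β estimated at roughly 3:2), so the new C4 centre of 9 (β-face attack, 3,4-cis) is secured by chromatographic separation from its 4α epimer and the minor 4→6 isomers, while C2 and C3 of both units are not touched and the excess of catechin suppresses over-alkylation.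

Step 5
Reactants: 9 fisetinidol-(4β→8)-catechin; 7 (+)-mollisacacidin
Product: 10 fisetinidol-(4β→8)-catechin-(6→4α)-fisetinidol (target)
Conditions: 9 (1 equiv), 7 (1.5 equiv, added in three portions), 0.1 M aq HCl, rt, 36 h, N2; Sephadex LH-20 (EtOH), then reversed-phase HPLC
Reagents that add atoms: none
Why: The same acid ionisation of 7 feeds a second SN1 Friedel–Crafts alkylation at C6 of the catechin ring, the only phloroglucinol-type carbon left and far more nucleophilic than the resorcinol-type A-ring carbons of the fisetinidol unit, and at this position flanked by two hydroxyls the cation is taken on its α-face, anti to its own 3-OH, which sets the new C4 as 3,4-trans (4α), the minor 4β epimer being removed by chromatography.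

**Compound list**

1 | 1-[4-(benzyloxy)-2-hydroxyphenyl]ethanone | CC(=O)c1ccc(OCc2ccccc2)cc1O | starting material
2 | 3,4-bis(benzyloxy)benzaldehyde | O=Cc1ccc(OCc2ccccc2)c(OCc2ccccc2)c1 | starting material
3 | (E)-1-[4-(benzyloxy)-2-hydroxyphenyl]-3-[3,4-bis(benzyloxy)phenyl]prop-2-en-1-one | O=C(/C=C/c1ccc(OCc2ccccc2)c(OCc2ccccc2)c1)c1ccc(OCc2ccccc2)cc1O | intermediate
4 | [(2R,3S)-3-[3,4-bis(benzyloxy)phenyl]oxiran-2-yl][4-(benzyloxy)-2-hydroxyphenyl]methanone | O=C(c1ccc(OCc2ccccc2)cc1O)[C@@H]1O[C@H]1c1ccc(OCc2ccccc2)c(OCc2ccccc2)c1 | intermediate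
5 | (2R,3R)-7-(benzyloxy)-2-[3,4-bis(benzyloxy)phenyl]-3-hydroxychroman-4-one (7,3',4'-tri-O-benzyl-(+)-fustin) | O=C1c2ccc(OCc3ccccc3)cc2O[C@H](c2ccc(OCc3ccccc3)c(OCc3ccccc3)c2)[C@H]1O | intermediate
6 | (2R,3R)-2-(3,4-dihydroxyphenyl)-3,7-dihydroxychroman-4-one ((+)-fustin) | O=C1c2ccc(O)cc2O[C@H](c2ccc(O)c(O)c2)[C@H]1O | intermediate
7 | (2R,3S,4R)-2-(3,4-dihydroxyphenyl)chromane-3,4,7-triol ((+)-mollisacacidin, 2,3-trans-3,4-trans) | Oc1ccc2c(c1)O[C@H](c1ccc(O)c(O)c1)[C@@H](O)[C@@H]2O | intermediate
8 | (2R,3S)-2-(3,4-dihydroxyphenyl)chromane-3,5,7-triol ((+)-catechin) | O[C@H]1Cc2c(O)cc(O)cc2O[C@@H]1c1ccc(O)c(O)c1 | starting material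
9 | fisetinidol-(4β→8)-catechin: (2R,3S)-catechin carrying at C8 a (2R,3S,4R)-2-(3,4-dihydroxyphenyl)-3,7-dihydroxychroman-4-yl group (3,4-cis) | Oc1ccc2c(c1)O[C@H](c1ccc(O)c(O)c1)[C@@H](O)[C@H]2c1c(O)cc(O)c2c1O[C@H](c1ccc(O)c(O)c1)[C@@H](O)C2 | intermediate
10 | fisetinidol-(4β→8)-catechin-(6→4α)-fisetinidol: the C8 unit as in 9, and at C6 a (2R,3S,4S)-2-(3,4-dihydroxyphenyl)-3,7-dihydroxychroman-4-yl group (3,4-trans) | Oc1ccc2c(c1)O[C@H](c1ccc(O)c(O)c1)[C@@H](O)[C@H]2c1c(O)c([C@@H]2c3ccc(O)cc3O[C@H](c3ccc(O)c(O)c3)[C@H]2O)c(O)c2c1O[C@H](c1ccc(O)c(O)c1)[C@@H](O)C2 | target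

**Summary**

Total step count: 5. Longest linear sequence: 5 (steps 1 to 5; compound 7 is made once in step 3 and used in both step 4 and step 5).

**Steps most likely to fail**

Step 2 (the proposed new cyclisation). The hydrogen-bonded 2'-hydroxychalcone may be epoxidised with lower enantioselectivity than simple chalcones, or in the opposite sense (the R catalyst is then used). Amine-promoted oxa-Michael closure to the flavanone, or 5-exo opening to the aurone hydrate, may also compete. The fallback uses established dihydroflavonol chemistry; it sets out from 1 and 2 and returns at 5. The phenol of 1 is masked with chloromethyl methyl ether and NaH in DMF to give 1-[4-(benzyloxy)-2-(methoxymethoxy)phenyl]ethanone F1. Claisen–Schmidt condensation of F1 with 2 gives the 2'-O-methoxymethyl chalcone F2. Juliá–Colonna epoxidation (poly-L-leucine, urea–hydrogen peroxide, DBU, THF) gives the (2R,3S)-epoxide F3. Methanolic HCl then removes the acetal, and the released phenol opens the epoxide at the benzylic carbon to give 5.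

Step 4 (first interflavan bond). The 3,4-cis adduct is expected to be the minor C8 diastereomer, and its separation from the 4α epimer is laborious.

Step 5 (second interflavan bond). C6 of the dimer is hindered, so self-condensation of the diol and some 4β attack can erode the yield. The fallback uses a pre-formed, isolable electrophile under neutral conditions; it sets out from 7 and 9 and returns at 10. Compound 7 is treated with phenylmethanethiol in acetic acid to give 4-benzylsulfanylfisetinidol F4 (C4 epimers converge on ionisation). Thiophilic activation with AgBF4 (THF, 0 °C) in the presence of one equivalent of 9 releases the C4 cation slowly, without protic acid or excess electrophile, and capture at C6 gives 10.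

**Further compounds**

F1 | step 2 | 1-[4-(benzyloxy)-2-(methoxymethoxy)phenyl]ethanone | CC(=O)c1ccc(OCc2ccccc2)cc1OCOC
F2 | step 2 | (E)-1-[4-(benzyloxy)-2-(methoxymethoxy)phenyl]-3-[3,4-bis(benzyloxy)phenyl]prop-2-en-1-one | O=C(/C=C/c1ccc(OCc2ccccc2)c(OCc2ccccc2)c1)c1ccc(OCc2ccccc2)cc1OCOC
F3 | step 2 | [(2R,3S)-3-[3,4-bis(benzyloxy)phenyl]oxiran-2-yl][4-(benzyloxy)-2-(methoxymethoxy)phenyl]methanone | O=C(c1ccc(OCc2ccccc2)cc1OCOC)[C@@H]1O[C@H]1c1ccc(OCc2ccccc2)c(OCc2ccccc2)c1
F4 | step 5 | 2,3-trans-3,4-trans-4-(benzylsulfanyl)-2-(3,4-dihydroxyphenyl)chromane-3,7-diol (4α epimer shown) | Oc1ccc2c(c1)O[C@H](c1ccc(O)c(O)c1)[C@@H](O)[C@@H]2SCc1ccccc1
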